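The route is built on cutting ring B (the propanoyl ring: C1 carbonyl, C2 acyl-bearing, C3, C4 gem-dimethyl, C5, C6 bridge-bearing) at C2–C3 and C6–C1. Because C4 is quaternary, ring B can never aromatise, so a cyclobutenone/ynol ether electrocyclic cascade stops at the cyclohexa-2,4-dienone. In one operation 3-ethoxy-2,4,4-trimethylcyclobut-2-en-1-one (from dimethylketene and 1-ethoxypropyne) and the push–pull ynone 1-ethoxypent-1-yn-3-one deliver ring B with its three oxygens, the acyl group and the future bridge carbon as a methyl. Hydrolysis, selenoxide dehydrogenation of that methyl and Michael capture by butanoylfilicinic acid then give the target.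

Key step: step 3

Remark: 14, 18 and 22 are enolised β-triketones; each is drawn as one tautomer and all tautomers count as the same compound. The target has no stereocenter; 8, 11, 19 and 20 are racemic or diastereomer mixtures whose stereocenters are erased within the route.

Step 1
Reactants: 1 2-methylpropanoyl chloride (isobutyryl chloride); 2 1-ethoxyprop-1-yne
Product: 4 3-ethoxy-2,4,4-trimethylcyclobut-2-en-1-one, via dimethylketene 3 (not isolated)
Conditions: Et3N, MeCN, rt to 45 °C, 1 added slowly
Reagents that add atoms: none
Why: Dehydrochlorination gives dimethylketene, whose carbonyl carbon is attacked by the methyl-bearing carbon of the ynol ether in a regioselective ketene–alkyne [2+2] cycloaddition, placing ethoxy at C3 and the gem-dimethyl carbon at C4; no stereocenter is formed.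

Step 2
Reactants: 5 ethoxyacetylene; 6 N-methoxy-N-methylpropanamide
Product: 9 1-ethoxypent-1-yn-3-one, via lithium ethoxyacetylide 7 (not isolated), via tetrahedral adduct 8 (not isolated)
Conditions: n-BuLi, THF, −78 °C; then 6, −78 to 0 °C; cold sat. aq NH4Cl
Reagents that add atoms: none
Why: Weinreb ketone synthesis: the chelated tetrahedral adduct persists until the cold, nearly neutral quench, so the ynone is never exposed to the acetylide and the acid-sensitive ynol ether survives.

Step 3
Reactants: 4 3-ethoxy-2,4,4-trimethylcyclobut-2-en-1-one; 9 1-ethoxypent-1-yn-3-one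
Product: 13 3,5-diethoxy-4,6,6-trimethyl-2-propanoylcyclohexa-2,4-dien-1-one, via vinylketene 10 (not isolated), via vinylcyclobutenone 11 (not isolated), via dienylketene 12 (not isolated)
Conditions: PhMe, 100 °C, sealed tube, 4 (1.5 equiv), 9 added over 6 h; then 110 °C
Reagents that add atoms: none
Why: Proposed new method: heating opens 4 by conrotatory four-electron electrocyclic cleavage of its C1–C4 bond to vinylketene 10, whose ketene carbon bonds to the propanoyl-bearing alkyne carbon of 9 (remote from ethoxy) and whose α-carbon bonds to the ethoxy-bearing one in a ketene–alkyne [2+2] cycloaddition to give 11 (target ring-B bonds C2–C3 and C6–C1); a second four-electron opening gives dienylketene 12, and thermal disrotatory six-electron electrocyclization between the ketene carbon and the dimethyl-substituted terminus closes the six-membered ring B (re-forming C3–C4). The closest known reaction type is the Danheiser annulation of cyclobutenone-derived vinylketenes with alkoxyalkynes, together with the known thermal ring closure of dienylketenes to 6,6-disubstituted cyclohexa-2,4-dienones; new are the acyl-substituted (push–pull) ynol ether and the terminus that cannot aromatise. No stereocenter is created in 13 (11 is racemic and its quaternary center is lost on ring opening). Regioselectivity of the [2+2] step is required and is secured by the ethoxy donor, which makes the acyl-bearing alkyne carbon the nucleophilic terminus that attacks the electrophilic ketene carbon; periselectivity over hetero-[4+2] addition at the ynone carbonyl is expected because ketenes engage ynol ethers through the [2+2] mode. Opening of 11 in the unproductive rotational sense is reversible, so material should drain through the (3E)-isomer 12, in which the ketene and ethoxyalkenyl groups are cis. The two methyl groups on C6 of 13 block tautomerisation to a phenol, and slow addition of 9 keeps its concentration low so that thermal loss of ethylene from the ynol ether should not compete.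

Step 4
Reactants: 13 3,5-diethoxy-4,6,6-trimethyl-2-propanoylcyclohexa-2,4-dien-1-one
Product: 14 3,5-dihydroxy-4,6,6-trimethyl-2-propanoylcyclohexa-2,4-dien-1-one
Conditions: 2 M aq HCl, THF, 50 °C
Reagents that add atoms: water, O
Why: Both ethyl enol ethers are vinylogous esters and should undergo acid-catalysed enol ether hydrolysis (C-protonation, addition of water, loss of ethanol) to the enolised β-triketone, while the acyl group and quaternary carbon are inert to dilute acid.

Step 5
Reactants: 15 phloroglucinol (benzene-1,3,5-triol); 16 butanoyl chloride
Product: 17 1-(2,4,6-trihydroxyphenyl)butan-1-one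
Conditions: AlCl3, PhNO2/CH2Cl2, 0 °C to rt; then ice, aq HCl
Reagents that add atoms: none
Why: Friedel–Crafts C-acylation of the symmetric, highly activated arene; the chelated aryl ketone is deactivated, so the reaction should stop at monoacylation.

Step 6
Reactants: 17 1-(2,4,6-trihydroxyphenyl)butan-1-one
Product: 18 2-butanoyl-3,5-dihydroxy-4,4-dimethylcyclohexa-2,5-dien-1-one (butanoylfilicinic acid)
Conditions: NaOMe, MeI (2.2 equiv), MeOH, 0 °C to rt; then aq HCl
Reagents that add atoms: iodomethane, CI
Why: Dearomatising double C-methylation of the acylphloroglucinol anion: the first methyl makes its own carbon the most nucleophilic site, so the second enters geminally, and the delocalised vinylogous acid anion that results is much slower to react a third time.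

Step 7
Reactants: 14 3,5-dihydroxy-4,6,6-trimethyl-2-propanoylcyclohexa-2,4-dien-1-one
Product: 19 3-hydroxy-4,6,6-trimethyl-4-(phenylselanyl)-2-propanoylcyclohex-2-ene-1,5-dione (racemic)
Conditions: PhSeCl, pyridine, CH2Cl2, 0 °C
Reagents that add atoms: benzeneselenenyl chloride, Cl[Se]c1ccccc1
Why: Electrophilic α-selenenylation of an enolised β-dicarbonyl at the methyl-bearing ring carbon C4, the site at which such 2-acyl triones take up carbon electrophiles; the new quaternary center forms as a racemate and is erased in step 8.

Step 8
Reactants: 19 3-hydroxy-4,6,6-trimethyl-4-(phenylselanyl)-2-propanoylcyclohex-2-ene-1,5-dione; 18 2-butanoyl-3,5-dihydroxy-4,4-dimethylcyclohexa-2,5-dien-1-one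
Product: 22 2-butanoyl-6-[(2,4-dihydroxy-3,3-dimethyl-6-oxo-5-propanoylcyclohexa-1,4-dien-1-yl)methyl]-3,5-dihydroxy-4,4-dimethylcyclohexa-2,5-dien-1-one (target), via selenoxide 20 (not isolated), via exocyclic enetrione 21 (not isolated)
Conditions: mCPBA (1.0 equiv), CH2Cl2, −78 °C; then 18 (1.5 equiv), −78 °C to rt
Reagents that add atoms: none
Why: Selenide oxidation at −78 °C consumes the peracid before 18 is added; on warming, selenoxide syn-elimination can only use the methyl hydrogens and gives the exocyclic enetrione, which the unsubstituted ring carbon of the acidic enol 18 captures by Michael addition without base, avoiding base-induced scrambling of the methylene bridge.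

Compound list
1 | 2-methylpropanoyl chloride (isobutyryl chloride) | CC(C)C(Cl)=O | starting material
2 | 1-ethoxyprop-1-yne | CCOC#CC | starting material
3 | dimethylketene (2-methylprop-1-en-1-one) | CC(C)=C=O | intermediate (not isolated)
4 | 3-ethoxy-2,4,4-trimethylcyclobut-2-en-1-one | CCOC1=C(C)C(=O)C1(C)C | intermediate
5 | ethoxyacetylene (ethoxyethyne) | CCOC#C | starting material
6 | N-methoxy-N-methylpropanamide | CCC(=O)N(C)OC | starting material
7 | lithium ethoxyacetylide | CCOC#C[Li] | intermediate (not isolated)
8 | lithium 1-ethoxy-3-[methoxy(methyl)amino]pent-1-yn-3-olate (racemic tetrahedral adduct) | CCOC#CC(CC)(O[Li])N(C)OC | intermediate (not isolated)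
9 | 1-ethoxypent-1-yn-3-one | CCOC#CC(=O)CC | intermediate
10 | 3-ethoxy-2,4-dimethylpenta-1,3-dien-1-one (vinylketene) | CCOC(=C(C)C)C(C)=C=O | intermediate (not isolated)
11 | 3-ethoxy-4-(1-ethoxy-2-methylprop-1-en-1-yl)-4-methyl-2-propanoylcyclobut-2-en-1-one (racemic) | CCC(=O)C1=C(OCC)C(C)(C(OCC)=C(C)C)C1=O | intermediate (not isolated)
12 | (3E)-3,5-diethoxy-4,6-dimethyl-2-propanoylhepta-1,3,5-trien-1-one (dienylketene) | CCC(=O)C(=C=O)/C(OCC)=C(/C)C(OCC)=C(C)C | intermediate (not isolated)
13 | 3,5-diethoxy-4,6,6-trimethyl-2-propanoylcyclohexa-2,4-dien-1-one | CCC(=O)C1=C(OCC)C(C)=C(OCC)C(C)(C)C1=O | intermediate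
14 | 3,5-dihydroxy-4,6,6-trimethyl-2-propanoylcyclohexa-2,4-dien-1-one (enol form of 2-propanoyl-4,6,6-trimethylcyclohexane-1,3,5-trione) | CCC(=O)C1=C(O)C(C)=C(O)C(C)(C)C1=O | intermediate
15 | phloroglucinol (benzene-1,3,5-triol) | Oc1cc(O)cc(O)c1 | starting material
16 | butanoyl chloride | CCCC(Cl)=O | starting material
17 | 1-(2,4,6-trihydroxyphenyl)butan-1-one | CCCC(=O)c1c(O)cc(O)cc1O | intermediate
18 | 2-butanoyl-3,5-dihydroxy-4,4-dimethylcyclohexa-2,5-dien-1-one (butanoylfilicinic acid) | CCCC(=O)C1=C(O)C(C)(C)C(O)=CC1=O | intermediate
19 | 3-hydroxy-4,6,6-trimethyl-4-(phenylselanyl)-2-propanoylcyclohex-2-ene-1,5-dione (racemic) | CCC(=O)C1=C(O)C(C)([Se]c2ccccc2)C(=O)C(C)(C)C1=O | intermediate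
20 | 4-(benzeneseleninyl)-3-hydroxy-4,6,6-trimethyl-2-propanoylcyclohex-2-ene-1,5-dione (diastereomer mixture) | CCC(=O)C1=C(O)C(C)([Se](=O)c2ccccc2)C(=O)C(C)(C)C1=O | intermediate (not isolated)
21 | 3-hydroxy-6,6-dimethyl-4-methylidene-2-propanoylcyclohex-2-ene-1,5-dione | CCC(=O)C1=C(O)C(=C)C(=O)C(C)(C)C1=O | intermediate (not isolated)
22 | 2-butanoyl-6-[(2,4-dihydroxy-3,3-dimethyl-6-oxo-5-propanoylcyclohexa-1,4-dien-1-yl)methyl]-3,5-dihydroxy-4,4-dimethylcyclohexa-2,5-dien-1-one | CCCC(=O)C1=C(O)C(C)(C)C(O)=C(CC2=C(O)C(C)(C)C(O)=C(C(=O)CC)C2=O)C1=O | target

Total step count: 8. Longest linear sequence: 5 steps (1, 3, 4, 7, 8).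

Steps most likely to fail

Step 3 (Proposed new method). The electron-poor ynol ether may be too slow a ketenophile, so that thermal ethylene loss from the ynol ether, self-condensation of the vinylketene or hetero-cycloaddition at the ynone carbonyl outruns the [2+2] event. The fallback sets out from 15 and returns at 14, using only known chemistry. Friedel–Crafts acylation of 15 with commercial propanoyl chloride (AlCl3, PhNO2/CH2Cl2) should give 1-(2,4,6-trihydroxyphenyl)propan-1-one F1. Dearomatising triple C-methylation of F1 (NaOMe, MeI, 3 equiv, MeOH) should then give 14 directly, the gem-dimethyl carbon and the ring methyl being installed by enolate alkylation instead of by the pericyclic cascade. Steps 7 and 8 follow unchanged.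

Step 8. Self-condensation of the transient exocyclic enetrione (hetero-Diels–Alder dimerisation) or interception of the nucleophile by electrophilic selenium by-products may outrun the Michael capture. The fallback sets out from 19 and returns at 22. Oxidation with mCPBA at −78 °C is run as before, but the enetrione 21 is released in the presence of morpholine, which should add at the exocyclic carbon faster than 21 can dimerise and scavenge the selenenic acid. This should give the storable Mannich base 3,5-dihydroxy-6,6-dimethyl-4-(morpholin-4-ylmethyl)-2-propanoylcyclohexa-2,4-dien-1-one F2. Heating F2 with 18 in toluene should then give 22 by retro-Mannich release of 21 at low stationary concentration, Michael capture by 18 and loss of morpholine.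

Step 7. Selenenylation may go to oxygen or to the acyl-bearing carbon, or selenium may be transferred back during isolation. The fallback sets out from 14 (with 18) and returns at 22, bypassing 19 and 20. TEMPO and PhI(OAc)2 in THF, −78 °C to rt, should dehydrogenate the methyl-bearing enol of 14 directly to enetrione 21, a known oxidation for C-methyl acyl triones. An excess of 18 in the flask then captures 21 by Michael addition. No new compound arises on this path (F0).

Further compounds
F1 | step 3 | 1-(2,4,6-trihydroxyphenyl)propan-1-one | CCC(=O)c1c(O)cc(O)cc1O
F2 | step 8 | 3,5-dihydroxy-6,6-dimethyl-4-(morpholin-4-ylmethyl)-2-propanoylcyclohexa-2,4-dien-1-one | CCC(=O)C1=C(O)C(CN2CCOCC2)=C(O)C(C)(C)C1=O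
F0 | step 7 | none | none
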